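**Retrosynthetic overview**

1. The target is the trans (3R,4R) lactone, numbered O1, C2 (carbonyl), C3, C4, C5, with ring A (3,4-dimethoxyphenyl) on the C3 methylene and ring B (3,4,5-trimethoxyphenyl) on the C4 methylene. The strategy rests on C4 carrying two CH2 groups, C5 and the ring B methylene: without ring B they are the two equivalent CH2O arms of a 3-substituted oxetane.
2. Last disconnection: the bond between the C4 methylene and ring B, made by nickel-catalysed reductive cross-electrophile coupling of the C4 iodomethyl lactone with 5-bromo-1,2,3-trimethoxybenzene; the iodide comes from the C4 hydroxymethyl lactone.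
3. Key disconnection: the O1-C5 bond. The oxetane of (R)-3-(3,4-dimethoxyphenyl)-2-(oxetan-3-yl)propanoic acid is opened by its own carboxyl group under acid catalysis, which closes the lactone and creates C4 from the two diastereotopic arms under control of C3.
4. The C3 centre of that acid is set by auxiliary-controlled benzylation of the N-[2-(oxetan-3-yl)acetyl] derivative of (R)-4-benzyloxazolidin-2-one with 3,4-dimethoxybenzyl bromide; the acyl unit comes from methyl 2-(oxetan-3-ylidene)acetate.
5. Ring order: both arenes and the oxetane are bought; the lactone is the only ring formed (step 6), at the expense of the oxetane.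

Key step: step 6

Remark: 3,4-dimethoxybenzyl bromide is taken as a purchased reagent and used freshly purified, and the oxetanyl carboxyl group is kept as ester, lithium salt or imide until step 5 so that no free oxetanyl acid is stored.

**Route**

Step 1
Reactants: 1 methyl 2-(oxetan-3-ylidene)acetate
Product: 2 methyl 2-(oxetan-3-yl)acetate
Conditions: H2 (1 atm), 10% Pd/C, EtOAc, rt
Reagents that add atoms: none
Why: Heterogeneous catalytic hydrogenation of the electron-poor exocyclic alkene is fast at room temperature and leaves the non-benzylic C-O bonds of the oxetane intact.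

Step 2
Reactants: 2 methyl 2-(oxetan-3-yl)acetate
Product: 3 lithium 2-(oxetan-3-yl)acetate
Conditions: LiOH·H2O (1.0 equiv), THF/H2O, 0 °C to rt; evaporation, toluene azeotrope, high vacuum
Reagents that add atoms: lithium hydroxide, [Li+].[OH-]
Why: Ester saponification with one equivalent of LiOH gives the carboxylate salt, which is never protonated, so the oxetane cannot be opened by its own carboxyl group before the C3 centre is in place.

Step 3
Reactants: 3 lithium 2-(oxetan-3-yl)acetate; 4 (R)-4-benzyloxazolidin-2-one
Product: 7 (R)-4-benzyl-3-[2-(oxetan-3-yl)acetyl]oxazolidin-2-one, via mixed pivalic anhydride 5 (not isolated), via N-lithio oxazolidinone 6 (not isolated)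
Conditions: 3, PivCl, THF, -20 to 0 °C; separately 4, n-BuLi, THF, -78 °C; combined at -78 °C, then 0 °C; aq NH4Cl
Reagents that add atoms: none
Why: N-acylation of a lithiated oxazolidinone by a mixed pivalic anhydride, which is attacked at the less hindered acyl carbon, is the standard way to load this auxiliary and needs neither a free acid nor an acid chloride that would endanger the oxetane.

Step 4
Reactants: 7 (R)-4-benzyl-3-[2-(oxetan-3-yl)acetyl]oxazolidin-2-one; 8 3,4-dimethoxybenzyl bromide (4-(bromomethyl)-1,2-dimethoxybenzene)
Product: 10 (R)-4-benzyl-3-[(R)-3-(3,4-dimethoxyphenyl)-2-(oxetan-3-yl)propanoyl]oxazolidin-2-one, via sodium enolate 9 (not isolated)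
Conditions: NaN(SiMe3)2, THF, -78 °C; then 8, -78 to -30 °C; chromatography to remove any minor diastereomer
Reagents that add atoms: none
Why: In this Evans alkylation the chelated (Z)-sodium enolate is shielded on one face by the benzyl group of the (R)-auxiliary, so the benzylic bromide enters from the opposite face and sets the (R) configuration at the future C3, as in known benzylations of β-branched N-acyl oxazolidinone enolates.

Step 5
Reactants: 10 (R)-4-benzyl-3-[(R)-3-(3,4-dimethoxyphenyl)-2-(oxetan-3-yl)propanoyl]oxazolidin-2-one
Product: 12 (R)-3-(3,4-dimethoxyphenyl)-2-(oxetan-3-yl)propanoic acid, via lithium peroxycarboxylate 11 (not isolated)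
Conditions: LiOH, 30% H2O2, THF/H2O, 0 °C; aq Na2SO3; CH2Cl2 wash (recovers 4); 1 M HCl to pH 3-4 at 0 °C, EtOAc; used at once
Reagents that add atoms: hydrogen peroxide, OO
Why: Hydroperoxide cleaves the exocyclic imide carbonyl selectively even in hindered α-branched N-acyl oxazolidinones without epimerising the α-centre, sulfite reduces the peracid salt, and the oxetane is stable to the basic medium.

Step 6
Reactants: 12 (R)-3-(3,4-dimethoxyphenyl)-2-(oxetan-3-yl)propanoic acid
Product: 13 (3R,4S)-3-(3,4-dimethoxybenzyl)-4-(hydroxymethyl)dihydrofuran-2(3H)-one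
Conditions: CSA (10 mol%), CH2Cl2 (0.05 M), rt, then 40 °C if cis isomer persists; filtration through silica, chromatography
Reagents that add atoms: none
Why: CSA protonates the oxetane oxygen, which makes both ring CH2 carbons electrophilic, and the carbonyl oxygen of the carboxyl group displaces the oxonium at one of them by backside attack, driven by release of four-ring strain, with proton loss giving the lactone and returning the catalyst. The closest known reaction type is the acid-promoted, sometimes spontaneous, isomerisation of 2-(oxetan-3-yl)acetic acids to 4-(hydroxymethyl)-γ-butyrolactones. The lactone ring O1-C2-C3-C4-C5 closes in the 5-exo-tet mode by formation of the O1-C5 bond while the C5-O bond of the oxetane breaks, and the other arm is freed as the C4 hydroxymethyl group. The new stereocentre C4 comes from the choice between the two diastereotopic CH2O arms and is controlled by the existing C3 centre (1,2-induction): in the transition state leading to the trans lactone the ring A benzyl group on C3 lies on the face of the forming ring opposite to the arm that stays behind, whereas attack at the other arm forces the two into a near-eclipsed cis relation. The step needs this diastereotopic-group selectivity, which rests on the C3 substituent and should be reinforced thermodynamically because acid-catalysed translactonisation (addition of the hydroxymethyl oxygen to C2 through a bicyclic orthoacid-type intermediate) can interconvert cis and trans lactones without touching C3, and it needs chemoselectivity for O-attack over Friedel-Crafts opening by ring A, which the five-ring closure by the better oxygen nucleophile under a weak acid at high dilution should secure. C3 is not enolised by CSA, and the cis isomer is removed by chromatography before any base is used, because its later epimerisation at C3 would give the enantiomeric series.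

Step 7
Reactants: 13 (3R,4S)-3-(3,4-dimethoxybenzyl)-4-(hydroxymethyl)dihydrofuran-2(3H)-one
Product: 14 (3R,4R)-3-(3,4-dimethoxybenzyl)-4-(iodomethyl)dihydrofuran-2(3H)-one
Conditions: PPh3, I2, imidazole, CH2Cl2, 0 °C to rt
Reagents that add atoms: iodine, II
Why: Appel-type iodination of the primary alcohol proceeds by SN2 displacement of an alkoxyphosphonium ion at the exocyclic CH2 under nearly neutral conditions and touches neither stereocentre.

Step 8
Reactants: 14 (3R,4R)-3-(3,4-dimethoxybenzyl)-4-(iodomethyl)dihydrofuran-2(3H)-one; 15 5-bromo-1,2,3-trimethoxybenzene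
Product: 16 (3R,4R)-3-(3,4-dimethoxybenzyl)-4-(3,4,5-trimethoxybenzyl)dihydrofuran-2(3H)-one
Conditions: NiBr2(dme) (10 mol%), 4,4'-di-tert-butyl-2,2'-bipyridine (10 mol%), Zn dust (2 equiv), NaI (25 mol%), DMA, 60 °C
Reagents that add atoms: none
Why: In this nickel-catalysed reductive cross-electrophile coupling the aryl bromide adds to zerovalent nickel, the primary iodide gives an alkyl radical that is captured at nickel, and reductive elimination forms the CH2-aryl bond while zinc turns the catalyst over; the lactone is tolerated and the radical sits on the exocyclic carbon, so C4 keeps its configuration.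

**Compound list**

1 | methyl 2-(oxetan-3-ylidene)acetate | COC(=O)C=C1COC1 | starting material
2 | methyl 2-(oxetan-3-yl)acetate | COC(=O)CC1COC1 | intermediate
3 | lithium 2-(oxetan-3-yl)acetate | [Li+].[O-]C(=O)CC1COC1 | intermediate
4 | (R)-4-benzyloxazolidin-2-one | O=C1N[C@H](Cc2ccccc2)CO1 | starting material
5 | 2-(oxetan-3-yl)acetic pivalic anhydride | CC(C)(C)C(=O)OC(=O)CC1COC1 | intermediate
6 | lithium salt of (R)-4-benzyloxazolidin-2-one | [Li+].O=C1[N-][C@H](Cc2ccccc2)CO1 | intermediate
7 | (R)-4-benzyl-3-[2-(oxetan-3-yl)acetyl]oxazolidin-2-one | O=C(CC1COC1)N1C(=O)OC[C@H]1Cc1ccccc1 | intermediate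
8 | 3,4-dimethoxybenzyl bromide | COc1ccc(CBr)cc1OC | starting material
9 | sodium (Z)-enolate of 7 | [Na+].[O-]/C(=C\C1COC1)N1C(=O)OC[C@H]1Cc1ccccc1 | intermediate
10 | (R)-4-benzyl-3-[(R)-3-(3,4-dimethoxyphenyl)-2-(oxetan-3-yl)propanoyl]oxazolidin-2-one | COc1ccc(C[C@@H](C(=O)N2C(=O)OC[C@H]2Cc2ccccc2)C2COC2)cc1OC | intermediate
11 | lithium (R)-3-(3,4-dimethoxyphenyl)-2-(oxetan-3-yl)propaneperoxoate | [Li+].COc1ccc(C[C@@H](C(=O)O[O-])C2COC2)cc1OC | intermediate
12 | (R)-3-(3,4-dimethoxyphenyl)-2-(oxetan-3-yl)propanoic acid | COc1ccc(C[C@@H](C(=O)O)C2COC2)cc1OC | intermediate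
13 | (3R,4S)-3-(3,4-dimethoxybenzyl)-4-(hydroxymethyl)dihydrofuran-2(3H)-one | COc1ccc(C[C@H]2C(=O)OC[C@@H]2CO)cc1OC | intermediate
14 | (3R,4R)-3-(3,4-dimethoxybenzyl)-4-(iodomethyl)dihydrofuran-2(3H)-one | COc1ccc(C[C@H]2C(=O)OC[C@@H]2CI)cc1OC | intermediate
15 | 5-bromo-1,2,3-trimethoxybenzene | COc1cc(Br)cc(OC)c1OC | starting material
16 | (3R,4R)-3-(3,4-dimethoxybenzyl)-4-(3,4,5-trimethoxybenzyl)dihydrofuran-2(3H)-one | COc1ccc(C[C@H]2C(=O)OC[C@@H]2Cc2cc(OC)c(OC)c(OC)c2)cc1OC | target

Total step count: 8. Longest linear sequence: 8 steps (1 to 16).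

**Steps most likely to fail**

Step 6. The two diastereotopic CH2O arms may be discriminated poorly, equilibration between the cis and trans lactones may be slow, or ring A may open the activated oxetane in a Friedel-Crafts sense. The fallback fixes C4 first and sets C3 afterwards by trans-selective enolate alkylation. Of the main route it keeps only 3,4-dimethoxybenzyl bromide 8, from which it sets out as the C3 electrophile, and it comes back at the target 16.
- 3-(3,4,5-Trimethoxyphenyl)propanoic acid would be loaded on (S)-4-benzyloxazolidin-2-one (PivCl, Et3N, LiCl, THF) to give (S)-4-benzyl-3-[3-(3,4,5-trimethoxyphenyl)propanoyl]oxazolidin-2-one F1.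
- Its sodium (Z)-enolate F2 (NaN(SiMe3)2, THF, -78 °C) would be alkylated with tert-butyl bromoacetate to give (S)-4-benzyl-3-[(R)-4-tert-butoxy-4-oxo-2-(3,4,5-trimethoxybenzyl)butanoyl]oxazolidin-2-one F3.
- LiBH4 (THF, a little water, 0 °C) should reduce the imide carbonyl and release the auxiliary, giving tert-butyl (R)-4-hydroxy-3-(3,4,5-trimethoxybenzyl)butanoate F4.
- TsOH in warm toluene should close (R)-4-(3,4,5-trimethoxybenzyl)dihydrofuran-2(3H)-one F5.
- The lithium enolate of F5, F6 (LiN(SiMe3)2, THF, -78 °C), would be benzylated by 8 on the face opposite to the C4 substituent to give 16.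

Step 8. Hydrodehalogenation or dimerisation of the alkyl iodide may outpace cross-coupling with the electron-rich aryl bromide, which adds slowly to nickel. The fallback separates metalation from coupling, sets out from iodide 14 and comes back at 16. Zinc insertion (Zn dust activated with TMSCl and 1,2-dibromoethane, LiCl, THF, 40 °C) should give (3R,4R)-3-(3,4-dimethoxybenzyl)-4-[(iodozincio)methyl]dihydrofuran-2(3H)-one F7. A Negishi coupling of F7 with 15 (Pd(OAc)2, 2-dicyclohexylphosphino-2',6'-dimethoxybiphenyl, THF/NMP, 50 °C) should then form the CH2-aryl bond.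

Step 4. C-alkylation of the β-branched enolate may be sluggish while the electron-rich benzylic bromide decomposes, or facial control may be incomplete. The fallback sets C3 by catalytic asymmetric hydrogenation instead of an auxiliary, sets out from ester 2 and comes back at acid 12.
- The lithium enolate of methyl 2-(oxetan-3-yl)acetate F8 (LiN(iPr)2, THF, -78 °C) would add to 3,4-dimethoxybenzaldehyde to give methyl 3-(3,4-dimethoxyphenyl)-3-hydroxy-2-(oxetan-3-yl)propanoate F9.
- Acetylation (Ac2O, DMAP, CH2Cl2) to methyl 3-acetoxy-3-(3,4-dimethoxyphenyl)-2-(oxetan-3-yl)propanoate F10 and elimination with DBU should give methyl (E)-3-(3,4-dimethoxyphenyl)-2-(oxetan-3-yl)acrylate F11.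
- Saponification (LiOH, THF/H2O) should give (E)-3-(3,4-dimethoxyphenyl)-2-(oxetan-3-yl)acrylic acid F12, handled as its triethylammonium salt so that the oxetane is not opened.
- That salt would be hydrogenated in MeOH under H2 pressure with Ru(OAc)2(BINAP). The sense of induction is not predicted here; the ligand enantiomer is the one that a test run shows to give the (R)-acid. Cold acidification to pH 3-4 then gives 12. α-Branched (E)-cinnamic acids are a well-established substrate class for this hydrogenation.

**Further compounds**

F1 | step 6 | (S)-4-benzyl-3-[3-(3,4,5-trimethoxyphenyl)propanoyl]oxazolidin-2-one | COc1cc(CCC(=O)N2C(=O)OC[C@@H]2Cc2ccccc2)cc(OC)c1OC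
F2 | step 6 | sodium (Z)-enolate of F1 | [Na+].[O-]/C(=C\Cc1cc(OC)c(OC)c(OC)c1)N1C(=O)OC[C@@H]1Cc1ccccc1
F3 | step 6 | (S)-4-benzyl-3-[(R)-4-tert-butoxy-4-oxo-2-(3,4,5-trimethoxybenzyl)butanoyl]oxazolidin-2-one | COc1cc(C[C@H](CC(=O)OC(C)(C)C)C(=O)N2C(=O)OC[C@@H]2Cc2ccccc2)cc(OC)c1OC
F4 | step 6 | tert-butyl (R)-4-hydroxy-3-(3,4,5-trimethoxybenzyl)butanoate | COc1cc(C[C@H](CC(=O)OC(C)(C)C)CO)cc(OC)c1OC
F5 | step 6 | (R)-4-(3,4,5-trimethoxybenzyl)dihydrofuran-2(3H)-one | O=C1C[C@@H](Cc2cc(OC)c(OC)c(OC)c2)CO1
F6 | step 6 | lithium enolate of F5 | [Li+].[O-]C1=C[C@@H](Cc2cc(OC)c(OC)c(OC)c2)CO1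
F7 | step 8 | (3R,4R)-3-(3,4-dimethoxybenzyl)-4-[(iodozincio)methyl]dihydrofuran-2(3H)-one | COc1ccc(C[C@H]2C(=O)OC[C@@H]2C[Zn]I)cc1OC
F8 | step 4 | lithium enolate of methyl 2-(oxetan-3-yl)acetate | [Li+].[O-]C(OC)=CC1COC1
F9 | step 4 | methyl 3-(3,4-dimethoxyphenyl)-3-hydroxy-2-(oxetan-3-yl)propanoate (mixture of diastereomers) | COc1ccc(C(O)C(C(=O)OC)C2COC2)cc1OC
F10 | step 4 | methyl 3-acetoxy-3-(3,4-dimethoxyphenyl)-2-(oxetan-3-yl)propanoate (mixture of diastereomers) | COc1ccc(C(OC(C)=O)C(C(=O)OC)C2COC2)cc1OC
F11 | step 4 | methyl (E)-3-(3,4-dimethoxyphenyl)-2-(oxetan-3-yl)acrylate | COC(=O)/C(=C/c1ccc(OC)c(OC)c1)C1COC1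
F12 | step 4 | (E)-3-(3,4-dimethoxyphenyl)-2-(oxetan-3-yl)acrylic acid | OC(=O)/C(=C/c1ccc(OC)c(OC)c1)C1COC1
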